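The decalin is disconnected across ring B at C5–C10 and C8–C9 (labdane numbering). The target's C15–C3 backbone, with the C9–C10 edge carrying the cis C20 methyl and C11 side chain, is the (E,E)-farnesol chain; the C7 oxygen sits at the 2-position of a C5–C8 diene. A type 1 intramolecular Diels–Alder reaction of an acyclic 2-silyloxydiene/farnesyl triene, tethered through C1–C4 and the preset C4 quaternary centre, closes both rings at once, forges the C5–C10 ring-fusion bond and sets C5, C9 and C10. Exocyclic methylenation, Luche reduction and acetylation finish the synthesis.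

Key step: step 10

Remark: atoms are numbered as in labdanes; in step 6 the ligand enantiomer is taken to be the one that gives (S)-10, and in the enzymatic fallback pig liver esterase is taken to leave the (R)-half-ester, the usual sense for long-chain 2-alkyl-2-methylmalonates.

Step 1
Reactants: 1 (2E,6E)-farnesol
Product: 2 (2E,6E)-farnesyl tert-butyldiphenylsilyl ether
Conditions: TBDPSCl, imidazole, DMF, 0 °C to rt
Reagents that add atoms: tert-butyl(chloro)diphenylsilane, CC(C)(C)[Si](Cl)(c1ccccc1)c1ccccc1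
Why: Silylation of the primary allylic alcohol gives an ether that should survive acid, base, heat and hydride until the last step; no stereocentre is formed.

Step 2
Reactants: 2 (2E,6E)-farnesyl tert-butyldiphenylsilyl ether
Product: 4 10,11-epoxyfarnesyl tert-butyldiphenylsilyl ether (racemic epoxide), via bromohydrin 3 (not isolated)
Conditions: NBS, THF/H2O, 0 °C; then K2CO3, MeOH, rt
Reagents that add atoms: water, O; N-bromosuccinimide, O=C1CCC(=O)N1Br
Why: In aqueous medium the terminal trisubstituted alkene should be attacked selectively by electrophilic bromine (bromohydrin formation, water opening the bromonium ion at the tertiary carbon) and base closes the epoxide by intramolecular Williamson substitution; the epoxide stereocentre is erased in step 3.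

Step 3
Reactants: 4 10,11-epoxyfarnesyl tert-butyldiphenylsilyl ether
Product: 6 (4E,8E)-10-(tert-butyldiphenylsilyloxy)-4,8-dimethyldeca-4,8-dien-1-ol, via aldehyde 5 (not isolated)
Conditions: H5IO6, THF/Et2O, 0 °C; aqueous wash, then NaBH4, MeOH, 0 °C
Reagents that add atoms: none
Why: Periodic acid hydrolyses the epoxide and cleaves the glycol (Malaprade-type cleavage, acetone lost) to the trisnor aldehyde, which borohydride reduces to the primary alcohol that becomes C3.

Step 4
Reactants: 6 (4E,8E)-10-(tert-butyldiphenylsilyloxy)-4,8-dimethyldeca-4,8-dien-1-ol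
Product: 7 tert-butyl{[(2E,6E)-10-iodo-3,7-dimethyldeca-2,6-dien-1-yl]oxy}diphenylsilane
Conditions: I2, PPh3, imidazole, CH2Cl2, 0 °C to rt
Reagents that add atoms: iodine, II
Why: Appel-type iodination converts the unhindered primary alcohol into the iodide by SN2 displacement of the oxyphosphonium ion without touching the alkenes.

Step 5
Reactants: 7 tert-butyl{[(2E,6E)-10-iodo-3,7-dimethyldeca-2,6-dien-1-yl]oxy}diphenylsilane; 8 dimethyl methylmalonate
Product: 9 dimethyl 2-[(4E,8E)-10-(tert-butyldiphenylsilyloxy)-4,8-dimethyldeca-4,8-dien-1-yl]-2-methylmalonate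
Conditions: NaH, THF/DMF, 0 °C; then 7, 60 °C
Reagents that add atoms: none
Why: Malonic ester alkylation (SN2 of the sodium enolate on the primary iodide) forms the C3–C4 bond and gives a prochiral quaternary carbon with two enantiotopic esters.

Step 6
Reactants: 9 dimethyl 2-[(4E,8E)-10-(tert-butyldiphenylsilyloxy)-4,8-dimethyldeca-4,8-dien-1-yl]-2-methylmalonate
Product: 10 methyl (2S,6E,10E)-12-(tert-butyldiphenylsilyloxy)-2-(hydroxymethyl)-2,6,10-trimethyldodeca-6,10-dienoate
Conditions: Et2Zn (10 mol %), chiral pipecolinol-derived tetradentate ligand (5 mol %), HSi(OMe)3, THF, 0 °C to rt; then K2CO3, MeOH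
Reagents that add atoms: none
Why: Zinc-catalysed desymmetrising hydrosilylation of an α,α-disubstituted malonic ester reduces one enantiotopic ester only, the chiral dinuclear zinc catalyst telling the methyl group from the alkyl chain and so setting the C4 quaternary centre as (S).

Step 7
Reactants: 10 methyl (2S,6E,10E)-12-(tert-butyldiphenylsilyloxy)-2-(hydroxymethyl)-2,6,10-trimethyldodeca-6,10-dienoate
Product: 11 methyl (2S,6E,10E)-12-(tert-butyldiphenylsilyloxy)-2-formyl-2,6,10-trimethyldodeca-6,10-dienoate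
Conditions: Dess–Martin periodinane, NaHCO3, CH2Cl2, 0 °C to rt
Reagents that add atoms: none
Why: Dess–Martin oxidation gives the aldehyde (future C5) under buffered conditions, and the quaternary α-carbon cannot epimerise.

Step 8
Reactants: 11 methyl (2S,6E,10E)-12-(tert-butyldiphenylsilyloxy)-2-formyl-2,6,10-trimethyldodeca-6,10-dienoate; 12 1-(triphenylphosphoranylidene)propan-2-one
Product: 13 methyl (2S,6E,10E)-12-(tert-butyldiphenylsilyloxy)-2,6,10-trimethyl-2-[(1E)-3-oxobut-1-en-1-yl]dodeca-6,10-dienoate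
Conditions: PhMe, 100 °C
Reagents that add atoms: none
Why: Wittig olefination with the stabilised ylide under neutral conditions (no retro-Claisen loss of the formyl group) should give the (E)-enone C5=C6–C7(=O)–C8.

Step 9
Reactants: 13 methyl (2S,6E,10E)-12-(tert-butyldiphenylsilyloxy)-2,6,10-trimethyl-2-[(1E)-3-oxobut-1-en-1-yl]dodeca-6,10-dienoate
Product: 14 methyl (2S,6E,10E)-2-[(1E)-3-(tert-butyldimethylsilyloxy)buta-1,3-dien-1-yl]-12-(tert-butyldiphenylsilyloxy)-2,6,10-trimethyldodeca-6,10-dienoate
Conditions: TBSOTf, Et3N, CH2Cl2, −78 to 0 °C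
Reagents that add atoms: tert-butyldimethylsilyl trifluoromethanesulfonate, CC(C)(C)[Si](C)(C)OS(=O)(=O)C(F)(F)F
Why: Soft enolisation and O-silylation (silyl enol ether formation) can occur only at the methyl group, because the γ-carbon C4 is quaternary, and gives the 2-silyloxy-1,3-diene.

Step 10
Reactants: 14 methyl (2S,6E,10E)-2-[(1E)-3-(tert-butyldimethylsilyloxy)buta-1,3-dien-1-yl]-12-(tert-butyldiphenylsilyloxy)-2,6,10-trimethyldodeca-6,10-dienoate
Product: 16 methyl 15-(tert-butyldiphenylsilyloxy)-7-oxo-17-norlabd-13E-en-19-oate, via silyl enol ether 15 (not isolated)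
Conditions: mesitylene (0.01 M), BHT, base-washed sealed tube, 210 °C; then 1 M HCl, THF, 0 °C
Reagents that add atoms: none
Why: Thermal suprafacial [4+2] cycloaddition (type 1 intramolecular Diels–Alder reaction) between the 2-silyloxydiene C5=C6–C7=C8 and the C9=C10 alkene forms C5–C10 and C8–C9 in one concerted, asynchronous event; the closest known reaction type is the thermal cyclisation of unactivated 1,7,9-decatrienes to angular-methyl octalins. Ring B is closed as the new cyclohexene by the cycloaddition itself, and ring A is closed in the fused mode by the C5–C10 bond across the four-atom tether C1–C4, which adopts a chair. The (E)-geometry of the former farnesyl 6,7-alkene is transcribed into the cis relation of the C20 methyl (C10) and the C11 chain (C9), and the anti (trans-fused) chair transition state sets H5 trans to C20. The absolute sense comes from the C4 centre: the diene face is chosen so that the ester, not the methyl group, takes the axial tether position 1,3 to the incoming C20 methyl. Periselectivity is secured by tether length (the C13=C14 alkene would need a macrocyclic transition state) and the gem-disubstituted C4 should accelerate closure; the needed anti over syn preference rests only on the chair tether and is the weakest point, and dilute acid then unmasks the C7 ketone.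

Step 11
Reactants: 16 methyl 15-(tert-butyldiphenylsilyloxy)-7-oxo-17-norlabd-13E-en-19-oate
Product: 17 methyl 17-(dimethylamino)-15-(tert-butyldiphenylsilyloxy)-7-oxolabd-13E-en-19-oate (C8 epimers)
Conditions: LiN(SiMe3)2, THF, −78 °C; then CH2=NMe2+ I−, −78 °C to rt
Reagents that add atoms: dimethyl(methylidene)ammonium iodide, C=[N+](C)C.[I-]
Why: Kinetic deprotonation should occur at C8 (the axial hydrogen at C6 is screened by both the C20 methyl and the axial ester, as in the C2 enolisation of 3-keto-5α-steroids) and the Mannich reaction of the enolate brings in C17; the C8 configuration is immaterial.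

Step 12
Reactants: 17 methyl 17-(dimethylamino)-15-(tert-butyldiphenylsilyloxy)-7-oxolabd-13E-en-19-oate
Product: 19 methyl 15-(tert-butyldiphenylsilyloxy)-7-oxolabda-8(17),13E-dien-19-oate, via methiodide 18 (not isolated)
Conditions: MeI, THF, rt; then aq. NaHCO3, CH2Cl2, rt
Reagents that add atoms: iodomethane, CI
Why: N-Quaternisation followed by mild E1cB (Hofmann-type) elimination of trimethylamine gives the exocyclic α-methylene ketone under conditions too mild for migration of the double bond into the ring.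

Step 13
Reactants: 19 methyl 15-(tert-butyldiphenylsilyloxy)-7-oxolabda-8(17),13E-dien-19-oate
Product: 20 methyl 15-(tert-butyldiphenylsilyloxy)-7β-hydroxylabda-8(17),13E-dien-19-oate
Conditions: NaBH4, CeCl3·7H2O, MeOH, −78 °C
Reagents that add atoms: none
Why: Luche 1,2-reduction of the enone, with axial hydride delivery from the α face (only H5 and H9 are syn-axial), should give the equatorial 7β (7S) allylic alcohol.

Step 14
Reactants: 20 methyl 15-(tert-butyldiphenylsilyloxy)-7β-hydroxylabda-8(17),13E-dien-19-oate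
Product: 21 methyl 7β-acetoxy-15-(tert-butyldiphenylsilyloxy)labda-8(17),13E-dien-19-oate
Conditions: Ac2O, pyridine, DMAP (cat.), CH2Cl2, rt
Reagents that add atoms: acetic anhydride, CC(=O)OC(C)=O
Why: DMAP-catalysed acylation of the only free hydroxyl group installs the C7 acetate with retention.

Step 15
Reactants: 21 methyl 7β-acetoxy-15-(tert-butyldiphenylsilyloxy)labda-8(17),13E-dien-19-oate
Product: 22 methyl (4S,5R,7S,9R,10R)-7-acetoxy-15-hydroxylabda-8(17),13E-dien-19-oate (CNP0329157.1)
Conditions: HF·pyridine, THF/pyridine, 0 °C to rt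
Reagents that add atoms: none
Why: Fluoride-mediated Si–O cleavage under buffered, non-basic conditions frees the C15 allylic alcohol without acetate hydrolysis or migration.

Compound list
1 | (2E,6E)-farnesol | CC(C)=CCC/C(C)=C/CC/C(C)=C/CO | starting material
2 | (2E,6E)-farnesyl tert-butyldiphenylsilyl ether | CC(C)=CCC/C(C)=C/CC/C(C)=C/CO[Si](c1ccccc1)(c1ccccc1)C(C)(C)C | intermediate
3 | tert-butyl{[(2E,6E)-10-bromo-11-hydroxy-3,7,11-trimethyldodeca-2,6-dien-1-yl]oxy}diphenylsilane (bromohydrin, racemic) | CC(C)(O)C(Br)CC/C(C)=C/CC/C(C)=C/CO[Si](c1ccccc1)(c1ccccc1)C(C)(C)C | intermediate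
4 | 10,11-epoxyfarnesyl tert-butyldiphenylsilyl ether (racemic epoxide) | CC1(C)OC1CC/C(C)=C/CC/C(C)=C/CO[Si](c2ccccc2)(c2ccccc2)C(C)(C)C | intermediate
5 | (4E,8E)-10-(tert-butyldiphenylsilyloxy)-4,8-dimethyldeca-4,8-dienal | O=CCC/C(C)=C/CC/C(C)=C/CO[Si](c1ccccc1)(c1ccccc1)C(C)(C)C | intermediate
6 | (4E,8E)-10-(tert-butyldiphenylsilyloxy)-4,8-dimethyldeca-4,8-dien-1-ol | OCCC/C(C)=C/CC/C(C)=C/CO[Si](c1ccccc1)(c1ccccc1)C(C)(C)C | intermediate
7 | tert-butyl{[(2E,6E)-10-iodo-3,7-dimethyldeca-2,6-dien-1-yl]oxy}diphenylsilane | ICCC/C(C)=C/CC/C(C)=C/CO[Si](c1ccccc1)(c1ccccc1)C(C)(C)C | intermediate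
8 | dimethyl methylmalonate | COC(=O)C(C)C(=O)OC | starting material
9 | dimethyl 2-[(4E,8E)-10-(tert-butyldiphenylsilyloxy)-4,8-dimethyldeca-4,8-dien-1-yl]-2-methylmalonate | COC(=O)C(C)(CCC/C(C)=C/CC/C(C)=C/CO[Si](c1ccccc1)(c1ccccc1)C(C)(C)C)C(=O)OC | intermediate
10 | methyl (2S,6E,10E)-12-(tert-butyldiphenylsilyloxy)-2-(hydroxymethyl)-2,6,10-trimethyldodeca-6,10-dienoate | OC[C@](C)(CCC/C(C)=C/CC/C(C)=C/CO[Si](c1ccccc1)(c1ccccc1)C(C)(C)C)C(=O)OC | intermediate
11 | methyl (2S,6E,10E)-12-(tert-butyldiphenylsilyloxy)-2-formyl-2,6,10-trimethyldodeca-6,10-dienoate | O=C[C@](C)(CCC/C(C)=C/CC/C(C)=C/CO[Si](c1ccccc1)(c1ccccc1)C(C)(C)C)C(=O)OC | intermediate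
12 | 1-(triphenylphosphoranylidene)propan-2-one | CC(=O)C=P(c1ccccc1)(c1ccccc1)c1ccccc1 | starting material
13 | methyl (2S,6E,10E)-12-(tert-butyldiphenylsilyloxy)-2,6,10-trimethyl-2-[(1E)-3-oxobut-1-en-1-yl]dodeca-6,10-dienoate | CC(=O)/C=C/[C@](C)(CCC/C(C)=C/CC/C(C)=C/CO[Si](c1ccccc1)(c1ccccc1)C(C)(C)C)C(=O)OC | intermediate
14 | methyl (2S,6E,10E)-2-[(1E)-3-(tert-butyldimethylsilyloxy)buta-1,3-dien-1-yl]-12-(tert-butyldiphenylsilyloxy)-2,6,10-trimethyldodeca-6,10-dienoate | C=C(O[Si](C)(C)C(C)(C)C)/C=C/[C@](C)(CCC/C(C)=C/CC/C(C)=C/CO[Si](c1ccccc1)(c1ccccc1)C(C)(C)C)C(=O)OC | intermediate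
15 | methyl 7-(tert-butyldimethylsilyloxy)-15-(tert-butyldiphenylsilyloxy)-17-norlabda-6,13E-dien-19-oate (trans-fused; 5α-H, 9α-H, 10β-methyl, 4β-ester) | CC(C)(C)[Si](C)(C)OC1=C[C@@H]2[C@](C)(CCC[C@]2(C)C(=O)OC)[C@@H](CC/C(C)=C/CO[Si](c3ccccc3)(c3ccccc3)C(C)(C)C)C1 | intermediate
16 | methyl 15-(tert-butyldiphenylsilyloxy)-7-oxo-17-norlabd-13E-en-19-oate | O=C1C[C@@H]2[C@](C)(CCC[C@]2(C)C(=O)OC)[C@@H](CC/C(C)=C/CO[Si](c3ccccc3)(c3ccccc3)C(C)(C)C)C1 | intermediate
17 | methyl 17-(dimethylamino)-15-(tert-butyldiphenylsilyloxy)-7-oxolabd-13E-en-19-oate (C8 epimers) | CN(C)CC1C(=O)C[C@@H]2[C@](C)(CCC[C@]2(C)C(=O)OC)[C@H]1CC/C(C)=C/CO[Si](c3ccccc3)(c3ccccc3)C(C)(C)C | intermediate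
18 | N-methyl ammonium iodide of 17 (methiodide) | C[N+](C)(C)CC1C(=O)C[C@@H]2[C@](C)(CCC[C@]2(C)C(=O)OC)[C@H]1CC/C(C)=C/CO[Si](c3ccccc3)(c3ccccc3)C(C)(C)C.[I-] | intermediate
19 | methyl 15-(tert-butyldiphenylsilyloxy)-7-oxolabda-8(17),13E-dien-19-oate | C=C1C(=O)C[C@@H]2[C@](C)(CCC[C@]2(C)C(=O)OC)[C@H]1CC/C(C)=C/CO[Si](c3ccccc3)(c3ccccc3)C(C)(C)C | intermediate
20 | methyl 15-(tert-butyldiphenylsilyloxy)-7β-hydroxylabda-8(17),13E-dien-19-oate | C=C1[C@@H](O)C[C@@H]2[C@](C)(CCC[C@]2(C)C(=O)OC)[C@H]1CC/C(C)=C/CO[Si](c3ccccc3)(c3ccccc3)C(C)(C)C | intermediate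
21 | methyl 7β-acetoxy-15-(tert-butyldiphenylsilyloxy)labda-8(17),13E-dien-19-oate | C=C1[C@@H](OC(C)=O)C[C@@H]2[C@](C)(CCC[C@]2(C)C(=O)OC)[C@H]1CC/C(C)=C/CO[Si](c3ccccc3)(c3ccccc3)C(C)(C)C | intermediate
22 | methyl (4S,5R,7S,9R,10R)-7-acetoxy-15-hydroxylabda-8(17),13E-dien-19-oate (CNP0329157.1) | C=C1[C@@H](OC(C)=O)C[C@@H]2[C@](C)(CCC[C@]2(C)C(=O)OC)[C@H]1CC/C(C)=C/CO | target

Total step count: 15. Longest linear sequence: 15 steps (1 to 22).

Steps most likely to fail

Step 10, where the temperature that the unactivated alkene demands may erode the anti/syn (ring-fusion) selectivity of the cycloaddition. The fallback sets out from 15 and comes back at 16. The crude cycloadduct mixture 15 is not hydrolysed but oxidised with Pd(OAc)2 in MeCN (Saegusa–Ito oxidation) to the 5-en-7-one, methyl 15-(tert-butyldiphenylsilyloxy)-7-oxo-17-norlabda-5,13E-dien-19-oate F1. This erases C5 and merges both ring-fusion isomers. Conjugate reduction with [(Ph3P)CuH]6 and PhSiH3 in PhMe should then deliver hydride to C5 from the α face, opposite the C20 methyl and the axial ester, and give trans-fused 16, so that C5 is set by reduction and no longer by the cycloaddition.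

Step 6, where discrimination between the enantiotopic esters (methyl against a long alkyl chain) may be incomplete, or the hydroxy ester may be reduced further to the diol. The fallback sets out from 9 and comes back at 10. Pig liver esterase (phosphate buffer pH 7.5, DMSO co-solvent) hydrolyses one ester to the half-ester, (2R)-2-(methoxycarbonyl)-2-methyl-alkanoic acid F2. LiBH4 on the lithium carboxylate reduces the remaining ester selectively to the hydroxy acid F3. Esterification with TMSCHN2 in MeOH/PhMe gives 10.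

Step 11, where enolisation towards C6 may compete and place the aminomethyl group at the wrong carbon. The fallback sets out from 15 and comes back at 17. Compound 15 is oxidised as above to the 5-en-7-one F1, in which C6 is vinylic and C8 is the only enolisable position. LiN(SiMe3)2 and then dimethyl(methylidene)ammonium iodide give the α′-Mannich base, methyl 17-(dimethylamino)-15-(tert-butyldiphenylsilyloxy)-7-oxolabda-5,13E-dien-19-oate F4. Conjugate reduction of C5=C6 with [(Ph3P)CuH]6, hydride entering from the α face, returns to the route at 17.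

Further compounds
F1 | step 10 | methyl 15-(tert-butyldiphenylsilyloxy)-7-oxo-17-norlabda-5,13E-dien-19-oate | O=C1C=C2[C@](C)(CCC[C@]2(C)C(=O)OC)[C@@H](CC/C(C)=C/CO[Si](c3ccccc3)(c3ccccc3)C(C)(C)C)C1
F2 | step 6 | (2R,6E,10E)-12-(tert-butyldiphenylsilyloxy)-2-(methoxycarbonyl)-2,6,10-trimethyldodeca-6,10-dienoic acid | COC(=O)[C@](C)(CCC/C(C)=C/CC/C(C)=C/CO[Si](c1ccccc1)(c1ccccc1)C(C)(C)C)C(=O)O
F3 | step 6 | (2S,6E,10E)-12-(tert-butyldiphenylsilyloxy)-2-(hydroxymethyl)-2,6,10-trimethyldodeca-6,10-dienoic acid | OC[C@](C)(CCC/C(C)=C/CC/C(C)=C/CO[Si](c1ccccc1)(c1ccccc1)C(C)(C)C)C(=O)O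
F4 | step 11 | methyl 17-(dimethylamino)-15-(tert-butyldiphenylsilyloxy)-7-oxolabda-5,13E-dien-19-oate (C8 epimers) | CN(C)CC1C(=O)C=C2[C@](C)(CCC[C@]2(C)C(=O)OC)[C@H]1CC/C(C)=C/CO[Si](c3ccccc3)(c3ccccc3)C(C)(C)C
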